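**Plan**
- Cuts: first the O8 acyl bond (side chain) and the C15 oxidation level. Then C5–C6 and O6–C12 together, then C7–C8 (aldol), then C1=C10 (Wittig). The C4=C5 iodoalkene goes back to a malonate.
- Enabling feature: in the ten-membered ring C1–C10, C6 is the allylic carbinol carbon beside C4=C5. It is also the oxygen-bearing atom of the five-membered lactone ring (O6, C6, C7, C11, C12). C6–C7–C11(=C13)–C12 is the carbon chain of itaconic acid, so an alkoxide created at C6 sits 1,4 to the C12 ester.
- Forward: fragment A (C1–C5, C15) and fragment B (C8–C10, C14) join at C1=C10. The C8 aldehyde and fragment C (C6, C7, C11–C13) join at C7–C8. Step 19 closes the carbocycle and then the lactone in the same flask; the C15 aldehyde and the side chain come last.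
- Stereochemistry: iodine cis to C3 comes from a decarboxylative elimination and C9 cis to C2 from a stabilised ylide. C7 and C8 come from an auxiliary-controlled syn-aldol, and C6 from Felkin–Anh addition next to C7 during ring closure.

Key step: step 19

Remark: C1–C15 are germacrane atom labels, used for open-chain intermediates as well (TBS = tert-butyldimethylsilyl, TBDPS = tert-butyldiphenylsilyl); the CIP letter at C7 is S in 31 only because silicon on O8 raises the rank of C8, the spatial arrangement being that of the target.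

**Step 1**
Reactants: 1 diethyl malonate; 2 2-(2-bromoethyl)-1,3-dioxolane
Product: 3 diethyl 2-[2-(1,3-dioxolan-2-yl)ethyl]malonate
Conditions: NaH, NaI (cat.), THF/DMF, 0 to 60 °C
Reagents that add atoms: none
Why: Malonic ester alkylation (SN2 of the sodium enolate on a primary bromide) should join C3 to C4, and an excess of 1 keeps dialkylation down.

**Step 2**
Reactants: 3 diethyl 2-[2-(1,3-dioxolan-2-yl)ethyl]malonate
Product: 4 diethyl 2-(diiodomethyl)-2-[2-(1,3-dioxolan-2-yl)ethyl]malonate
Conditions: NaH, Et2O, reflux; CHI3, reflux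
Reagents that add atoms: iodoform, IC(I)I
Why: Diiodomethylation of a substituted malonate anion with iodoform is a known C-alkylation that brings in C5 together with both iodine atoms needed for the next step.

**Step 3**
Reactants: 4 diethyl 2-(diiodomethyl)-2-[2-(1,3-dioxolan-2-yl)ethyl]malonate
Product: 6 (E)-2-[2-(1,3-dioxolan-2-yl)ethyl]-3-iodoprop-2-enoic acid, via dipotassium malonate 5 (not isolated)
Conditions: KOH, EtOH/H2O, reflux; then cold 1 M HCl to pH 4
Reagents that add atoms: potassium hydroxide, [K+].[OH-]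
Why: Saponification gives 5, which loses CO2 and iodide in an anti decarboxylative elimination (Grob-type fragmentation, known for diiodomethyl malonates) that leaves the remaining iodine trans to the carboxylate and so cis to C3, while the dioxolane is inert to base.

**Step 4**
Reactants: 6 (E)-2-[2-(1,3-dioxolan-2-yl)ethyl]-3-iodoprop-2-enoic acid
Product: 7 (E)-2-[2-(1,3-dioxolan-2-yl)ethyl]-3-iodoprop-2-en-1-ol
Conditions: LiAlH4, Et2O, 0 °C to rt
Reagents that add atoms: none
Why: Hydride reduction of the carboxylic acid with LiAlH4 is the standard way from (E)-3-iodo-2-alkylacrylic acids to the allylic alcohols and should leave the C–I bond, the alkene geometry and the acetal untouched.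

**Step 5**
Reactants: 7 (E)-2-[2-(1,3-dioxolan-2-yl)ethyl]-3-iodoprop-2-en-1-ol
Product: 8 TBDPS ether of 7
Conditions: TBDPSCl, imidazole, CH2Cl2, 0 °C to rt
Reagents that add atoms: tert-butyl(chloro)diphenylsilane, CC(C)(C)[Si](Cl)(c1ccccc1)c1ccccc1
Why: Imidazole-promoted silylation; TBDPS is chosen because it should outlast the acid of step 6, the selective TBS cleavage of step 12 and the Lewis acid of step 16, and falls together with the C8 silyl group in step 20.

**Step 6**
Reactants: 8 TBDPS ether of 7
Product: 9 (E)-4-{[(tert-butyldiphenylsilyl)oxy]methyl}-5-iodopent-4-enal (fragment A)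
Conditions: 1 M HCl, THF, rt
Reagents that add atoms: water, O
Why: Acid-catalysed acetal hydrolysis frees the C1 aldehyde, and neither the TBDPS ether nor the iodoalkene reacts with dilute aqueous acid at room temperature.

**Step 7**
Reactants: 10 (3-bromopropoxy)(tert-butyl)dimethylsilane
Product: 11 {3-[(tert-butyldimethylsilyl)oxy]propyl}triphenylphosphonium bromide
Conditions: PPh3, MeCN, reflux
Reagents that add atoms: triphenylphosphine, c1ccc(cc1)P(c1ccccc1)c1ccccc1
Why: SN2 quaternisation of PPh3 by a primary bromide gives the phosphonium salt that carries C8, C9 and C10, the TBS ether being stable in neutral refluxing MeCN.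

**Step 8**
Reactants: 11 {3-[(tert-butyldimethylsilyl)oxy]propyl}triphenylphosphonium bromide
Product: 14 methyl 4-[(tert-butyldimethylsilyl)oxy]-2-(triphenyl-λ5-phosphanylidene)butanoate (fragment B), via phosphorane 12 (not isolated), via acylphosphonium chloride 13 (not isolated)
Conditions: NaN(SiMe3)2 (1 equiv), THF, 0 °C; ClCO2Me, −78 °C; NaN(SiMe3)2 (1 equiv), −78 °C to rt
Reagents that add atoms: methyl chloroformate, COC(=O)Cl
Why: Deprotonation gives 12, C-acylation with the chloroformate gives 13 and the second equivalent of base gives the stabilised ylide, which is the known acylation route to α-substituted (alkoxycarbonyl)methylene phosphoranes and adds C14.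

**Step 9**
Reactants: 9 fragment A aldehyde; 14 fragment B ylide
Product: 15 methyl (2E,6E)-2-{2-[(tert-butyldimethylsilyl)oxy]ethyl}-6-{[(tert-butyldiphenylsilyl)oxy]methyl}-7-iodohepta-2,6-dienoate
Conditions: toluene, 90 °C
Reagents that add atoms: none
Why: Wittig olefination with a stabilised, α-substituted ylide should give the (E)-enoate with the ester trans to C2, which means C9 cis to C2 and thus the ring-cis C1=C10 geometry, while the iodoalkene and both silyl ethers are inert.

**Step 10**
Reactants: 15 dienoate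
Product: 16 (2E,6E)-2-{2-[(tert-butyldimethylsilyl)oxy]ethyl}-6-{[(tert-butyldiphenylsilyl)oxy]methyl}-7-iodohepta-2,6-dien-1-ol
Conditions: i-Bu2AlH (2.5 equiv), CH2Cl2, −78 °C; aq. potassium sodium tartrate
Reagents that add atoms: none
Why: 1,2-Reduction of the enoate with i-Bu2AlH (ester to allylic alcohol) turns C14 into CH2OH without touching the alkenyl iodide or either alkene geometry.

**Step 11**
Reactants: 16 dienol
Product: 17 C14 acetate of 16
Conditions: Ac2O, pyridine, DMAP (cat.), CH2Cl2, 0 °C
Reagents that add atoms: acetic anhydride, CC(=O)OC(C)=O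
Why: DMAP-catalysed acetylation installs the C14 acetate of the target at the only free hydroxyl.

**Step 12**
Reactants: 17 C14 acetate
Product: 18 (2E,6E)-6-{[(tert-butyldiphenylsilyl)oxy]methyl}-2-(2-hydroxyethyl)-7-iodohepta-2,6-dien-1-yl acetate
Conditions: HF·pyridine, pyridine, THF, 0 °C
Reagents that add atoms: none
Why: Fluoride-mediated desilylation under buffered HF·pyridine distinguishes the primary TBS ether from the far more robust TBDPS ether and leaves the acetate alone.

**Step 13**
Reactants: 18 C8 alcohol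
Product: 19 (2E,6E)-6-{[(tert-butyldiphenylsilyl)oxy]methyl}-7-iodo-2-(2-oxoethyl)hepta-2,6-dien-1-yl acetate (C8 aldehyde)
Conditions: Dess–Martin periodinane, NaHCO3, CH2Cl2, 0 °C; used at once
Reagents that add atoms: none
Why: Buffered Dess–Martin oxidation works under neutral conditions, which is what a β,γ-unsaturated aldehyde needs to stay out of conjugation.

**Step 14**
Reactants: 20 dimethyl itaconate
Product: 21 3-(methoxycarbonyl)but-3-enoic acid
Conditions: LiOH (1.0 equiv), THF/H2O, 0 °C; then 1 M HCl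
Reagents that add atoms: lithium hydroxide, [Li+].[OH-]
Why: Regioselective half-saponification of an itaconate diester works because the unconjugated C6 ester is more electrophilic than the acrylate ester at C12, and the low temperature should keep C11=C13 in place.

**Step 15**
Reactants: 21 3-(methoxycarbonyl)but-3-enoic acid; 22 (R)-4-benzyl-1,3-thiazolidine-2-thione
Product: 24 methyl 4-[(4R)-4-benzyl-2-thioxo-1,3-thiazolidin-3-yl]-2-methylidene-4-oxobutanoate (fragment C), via O-acylisourea 23 (not isolated)
Conditions: EDC·HCl, DMAP (cat.), CH2Cl2, 0 °C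
Reagents that add atoms: none
Why: Carbodiimide coupling through 23 (Steglich-type N-acylation) is the usual way to N-acyl thiazolidinethiones, and short contact with catalytic DMAP at 0 °C should keep C11=C13 from moving into conjugation.

**Step 16**
Reactants: 24 fragment C thioimide; 19 C8 aldehyde
Product: 26 (7R,8S) syn-aldol adduct (C6 thioimide; C8 OH; C12 methyl ester), via titanium enolate 25 (not isolated)
Conditions: 24, TiCl4, i-Pr2NEt, NMP, CH2Cl2, −78 °C; then 19, −78 to −40 °C; aq. NH4Cl
Reagents that add atoms: none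
Why: Titanium-mediated syn-aldol (Crimmins aldol, amine plus NMP variant): soft enolisation gives the (Z)-enolate 25, which reacts at C7 through a non-chelated Zimmerman–Traxler chair on the face away from the benzyl group, so the (R)-auxiliary sets 7R and 8S with C11 and O8 syn.

**Step 17**
Reactants: 26 syn-aldol adduct
Product: 27 8-O-TBS ether of 26
Conditions: TBSOTf, 2,6-lutidine, CH2Cl2, −78 to 0 °C
Reagents that add atoms: tert-butyldimethylsilyl triflate, CC(C)(C)[Si](C)(C)OS(=O)(=O)C(F)(F)F
Why: Silylation with the triflate and a hindered pyridine base is fast at low temperature, so O8 is capped before it can close on the C12 ester, and the conditions are too mild to epimerise C7.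

**Step 18**
Reactants: 27 8-O-TBS thioimide
Product: 28 open-chain C5 iodide with C6 aldehyde (7R,8S; 8-O-TBS; 15-O-TBDPS; 14-OAc; C12 methyl ester)
Conditions: i-Bu2AlH (about 1.1 equiv, added until the yellow colour fades), CH2Cl2, −78 °C; aq. potassium sodium tartrate
Reagents that add atoms: none
Why: Partial reduction of the activated N-acyl thiazolidinethione by i-Bu2AlH (reductive auxiliary cleavage) is far faster than ester reduction and gives the aldehyde directly, avoiding a C6 alcohol that would lactonise on C12.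

**Step 19**
Reactants: 28 open-chain iodo aldehyde
Product: 31 protected germacranolide (8-O-TBS; 15-O-TBDPS; 14-OAc; trans-fused 6,12-olide; 6R), via alkenylchromium 29 (not isolated), via chromium alkoxide 30 (not isolated)
Conditions: CrCl2 (10 equiv), NiCl2 (2 mol %), DMSO/THF, slow addition to about 2 mM, 25 °C, then 45 °C; aq. NH4Cl
Reagents that add atoms: none
Why: CrCl2 reduces NiCl2 to zerovalent nickel, which inserts into the C5–I bond with retention of geometry and hands the alkenyl group to trivalent chromium to give 29, and 29 adds to the C6 aldehyde; this is the Nozaki–Hiyama–Kishi alkenyl iodide–aldehyde macrocyclisation, a reaction type already used for medium rings. The carbocycle closes 10-exo-trig at the carbonyl carbon, and the two ring-cis alkenes (C9 cis to C2, C3 cis to the C5 metal) fold the chain so that C5 and C6 can meet. The lactone ring closes 5-exo-trig when alkoxide 30 displaces methoxide at C12 on gentle warming, the behaviour known from chromium-mediated 2-(alkoxycarbonyl)allylations, which deliver α-methylene-γ-butyrolactones directly. C6 is the only new stereocentre and is steered by C7: with the branched C8 carbon anti to the incoming alkenyl group and H7 next to its trajectory (Felkin–Anh), O6 ends up syn to C11, which is the 6R alkoxide and leads to the less strained trans-fused lactone with C5 trans to C8. The step needs attack at the aldehyde only and ring closure ahead of dimerisation; the first is secured by the low basicity and high aldehyde preference of alkenylchromium, which spares acetate, acrylate ester, silyl ethers and the labile C7–H, the second by slow addition to about 2 mM. Acyl transfer to O6 consumes the alkoxide soon after it forms, so loss of the C8 silyloxy group or C6–C7 cleavage has little chance to start.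

**Step 20**
Reactants: 31 protected germacranolide
Product: 32 (6R,7R,8S)-14-acetoxy-8,15-dihydroxy germacranolide (8,15-diol)
Conditions: HF·pyridine (excess), THF, 0 °C to rt
Reagents that add atoms: none
Why: Fluoride-mediated desilylation with excess HF·pyridine removes both silyl ethers under mildly acidic conditions that spare the acetate, the α-methylene lactone and the ring alkenes and give O8 no basic push toward C12.

**Step 21**
Reactants: 32 8,15-diol
Product: 33 (6R,7R,8S)-14-acetoxy-8-hydroxy-15-oxo germacranolide (C15 enal)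
Conditions: MnO2, CH2Cl2, rt
Reagents that add atoms: none
Why: MnO2 oxidises only allylic alcohols, so C15 becomes the enal while the non-allylic secondary C8 hydroxyl stays free for acylation.

**Step 22**
Reactants: 34 ethyl 2-(hydroxymethyl)acrylate
Product: 35 ethyl 2-{[(tert-butyldimethylsilyl)oxy]methyl}acrylate
Conditions: TBSCl, imidazole, CH2Cl2, 0 °C to rt
Reagents that add atoms: tert-butyl(chloro)dimethylsilane, CC(C)(C)[Si](C)(C)Cl
Why: Imidazole-promoted silylation masks the primary hydroxyl of the side-chain building block.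

**Step 23**
Reactants: 35 ethyl 2-{[(tert-butyldimethylsilyl)oxy]methyl}acrylate
Product: 36 2-{[(tert-butyldimethylsilyl)oxy]methyl}acrylic acid
Conditions: LiOH, THF/H2O, 0 °C to rt; then dilute HCl to pH 4
Reagents that add atoms: lithium hydroxide, [Li+].[OH-]
Why: Saponification of the ethyl ester with LiOH gives the acid, the primary TBS ether being stable to cold aqueous base and to brief acidification to pH 4.

**Step 24**
Reactants: 33 C15 enal with free C8 hydroxyl; 36 2-{[(tert-butyldimethylsilyl)oxy]methyl}acrylic acid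
Product: 38 O-TBS ether of the target, via mixed anhydride 37 (not isolated)
Conditions: 36, 2,4,6-trichlorobenzoyl chloride, Et3N, toluene, rt; then 33, DMAP, rt
Reagents that add atoms: none
Why: Yamaguchi esterification through 37 is a proven way to acylate hindered secondary alcohols with acrylic acids, and O8 is the only hydroxyl left in 33.

**Step 25**
Reactants: 38 O-TBS ether of the target
Product: 39 CNP0198933.2
Conditions: HF·pyridine, THF, 0 °C
Reagents that add atoms: none
Why: Fluoride-mediated cleavage of the primary TBS ether with HF·pyridine is mild enough for the enal, both acrylate units, the acetate and the lactone.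

**Compound list**
1 | diethyl malonate | CCOC(=O)CC(=O)OCC | starting material
2 | 2-(2-bromoethyl)-1,3-dioxolane | BrCCC1OCCO1 | starting material
3 | diethyl 2-[2-(1,3-dioxolan-2-yl)ethyl]malonate | CCOC(=O)C(CCC1OCCO1)C(=O)OCC | intermediate
4 | diethyl 2-(diiodomethyl)-2-[2-(1,3-dioxolan-2-yl)ethyl]malonate | CCOC(=O)C(CCC1OCCO1)(C(I)I)C(=O)OCC | intermediate
5 | dipotassium 2-(diiodomethyl)-2-[2-(1,3-dioxolan-2-yl)ethyl]malonate (not isolated) | [K+].[K+].[O-]C(=O)C(CCC1OCCO1)(C(I)I)C([O-])=O | intermediate
6 | (E)-2-[2-(1,3-dioxolan-2-yl)ethyl]-3-iodoprop-2-enoic acid | OC(=O)/C(CCC1OCCO1)=C/I | intermediate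
7 | (E)-2-[2-(1,3-dioxolan-2-yl)ethyl]-3-iodoprop-2-en-1-ol | OC/C(CCC1OCCO1)=C/I | intermediate
8 | tert-butyl{[(E)-2-[2-(1,3-dioxolan-2-yl)ethyl]-3-iodoprop-2-en-1-yl]oxy}diphenylsilane | CC(C)(C)[Si](OC/C(CCC1OCCO1)=C/I)(c1ccccc1)c1ccccc1 | intermediate
9 | (E)-4-{[(tert-butyldiphenylsilyl)oxy]methyl}-5-iodopent-4-enal (fragment A, C1–C5 and C15, iodine cis to C3) | O=CCC/C(CO[Si](c1ccccc1)(c1ccccc1)C(C)(C)C)=C\I | intermediate
10 | (3-bromopropoxy)(tert-butyl)dimethylsilane | CC(C)(C)[Si](C)(C)OCCCBr | starting material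
11 | {3-[(tert-butyldimethylsilyl)oxy]propyl}triphenylphosphonium bromide | CC(C)(C)[Si](C)(C)OCCC[P+](c1ccccc1)(c1ccccc1)c1ccccc1.[Br-] | intermediate
12 | {3-[(tert-butyldimethylsilyl)oxy]propylidene}triphenylphosphorane (not isolated) | CC(C)(C)[Si](C)(C)OCCC=P(c1ccccc1)(c1ccccc1)c1ccccc1 | intermediate
13 | {4-[(tert-butyldimethylsilyl)oxy]-1-methoxy-1-oxobutan-2-yl}triphenylphosphonium chloride (not isolated) | COC(=O)C(CCO[Si](C)(C)C(C)(C)C)[P+](c1ccccc1)(c1ccccc1)c1ccccc1.[Cl-] | intermediate
14 | methyl 4-[(tert-butyldimethylsilyl)oxy]-2-(triphenyl-λ5-phosphanylidene)butanoate (fragment B, C8–C10 and C14) | COC(=O)C(CCO[Si](C)(C)C(C)(C)C)=P(c1ccccc1)(c1ccccc1)c1ccccc1 | intermediate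
15 | methyl (2E,6E)-2-{2-[(tert-butyldimethylsilyl)oxy]ethyl}-6-{[(tert-butyldiphenylsilyl)oxy]methyl}-7-iodohepta-2,6-dienoate | COC(=O)/C(CCO[Si](C)(C)C(C)(C)C)=C/CC/C(CO[Si](c1ccccc1)(c1ccccc1)C(C)(C)C)=C\I | intermediate
16 | (2E,6E)-2-{2-[(tert-butyldimethylsilyl)oxy]ethyl}-6-{[(tert-butyldiphenylsilyl)oxy]methyl}-7-iodohepta-2,6-dien-1-ol | OC/C(CCO[Si](C)(C)C(C)(C)C)=C/CC/C(CO[Si](c1ccccc1)(c1ccccc1)C(C)(C)C)=C\I | intermediate
17 | (2E,6E)-2-{2-[(tert-butyldimethylsilyl)oxy]ethyl}-6-{[(tert-butyldiphenylsilyl)oxy]methyl}-7-iodohepta-2,6-dien-1-yl acetate | CC(=O)OC/C(CCO[Si](C)(C)C(C)(C)C)=C/CC/C(CO[Si](c1ccccc1)(c1ccccc1)C(C)(C)C)=C\I | intermediate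
18 | (2E,6E)-6-{[(tert-butyldiphenylsilyl)oxy]methyl}-2-(2-hydroxyethyl)-7-iodohepta-2,6-dien-1-yl acetate | CC(=O)OC/C(CCO)=C/CC/C(CO[Si](c1ccccc1)(c1ccccc1)C(C)(C)C)=C\I | intermediate
19 | (2E,6E)-6-{[(tert-butyldiphenylsilyl)oxy]methyl}-7-iodo-2-(2-oxoethyl)hepta-2,6-dien-1-yl acetate (C8 aldehyde) | CC(=O)OC/C(CC=O)=C/CC/C(CO[Si](c1ccccc1)(c1ccccc1)C(C)(C)C)=C\I | intermediate
20 | dimethyl itaconate | COC(=O)CC(=C)C(=O)OC | starting material
21 | 3-(methoxycarbonyl)but-3-enoic acid | COC(=O)C(=C)CC(=O)O | intermediate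
22 | (R)-4-benzyl-1,3-thiazolidine-2-thione | S=C1N[C@H](Cc2ccccc2)CS1 | starting material
23 | O-acylisourea from 21 and EDC (not isolated) | CCN=C(NCCCN(C)C)OC(=O)CC(=C)C(=O)OC | intermediate
24 | methyl 4-[(4R)-4-benzyl-2-thioxo-1,3-thiazolidin-3-yl]-2-methylidene-4-oxobutanoate (fragment C, C6, C7, C11–C13) | COC(=O)C(=C)CC(=O)N1C(=S)SC[C@H]1Cc1ccccc1 | intermediate
25 | (Z)-trichlorotitanium enolate of 24 (not isolated) | COC(=O)C(=C)/C=C(\O[Ti](Cl)(Cl)Cl)N1C(=S)SC[C@H]1Cc1ccccc1 | intermediate
26 | (7R,8S) syn-aldol adduct: C6 thioimide, C8 hydroxyl, C12 methyl ester, 14-OAc, 15-O-TBDPS, C5 iodide | O[C@@H](C/C(COC(C)=O)=C\CC/C(CO[Si](c1ccccc1)(c1ccccc1)C(C)(C)C)=C\I)[C@H](C(=O)N1C(=S)SC[C@H]1Cc1ccccc1)C(=C)C(=O)OC | intermediate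
27 | 8-O-TBS ether of 26 (7R,8S) | CC(C)(C)[Si](C)(C)O[C@@H](C/C(COC(C)=O)=C\CC/C(CO[Si](c1ccccc1)(c1ccccc1)C(C)(C)C)=C\I)[C@H](C(=O)N1C(=S)SC[C@H]1Cc1ccccc1)C(=C)C(=O)OC | intermediate
28 | open-chain C5 iodide with C6 aldehyde (7R,8S; 8-O-TBS, 15-O-TBDPS, 14-OAc, C12 methyl ester) | CC(C)(C)[Si](C)(C)O[C@@H](C/C(COC(C)=O)=C\CC/C(CO[Si](c1ccccc1)(c1ccccc1)C(C)(C)C)=C\I)[C@H](C=O)C(=C)C(=O)OC | intermediate
29 | C5 alkenylchromium dichloride from 28 (not isolated) | CC(C)(C)[Si](C)(C)O[C@@H](C/C(COC(C)=O)=C\CC/C(CO[Si](c1ccccc1)(c1ccccc1)C(C)(C)C)=C\[Cr](Cl)Cl)[C@H](C=O)C(=C)C(=O)OC | intermediate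
30 | ring-closed 6R chromium alkoxide, ten-membered ring, C12 methyl ester still open (not isolated) | CC(C)(C)[Si](C)(C)O[C@H]1C/C(COC(C)=O)=C\CC/C(CO[Si](c2ccccc2)(c2ccccc2)C(C)(C)C)=C\[C@@H](O[Cr](Cl)Cl)[C@@H]1C(=C)C(=O)OC | intermediate
31 | (6R,7S,8S by CIP)-14-acetoxy-8-(TBS-oxy)-15-(TBDPS-oxy)germacra-1(10),4,11(13)-trien-6,12-olide, both ring alkenes ring-cis, lactone trans-fused | CC(C)(C)[Si](C)(C)O[C@H]1C/C(COC(C)=O)=C\CC/C(CO[Si](c2ccccc2)(c2ccccc2)C(C)(C)C)=C\[C@H]2OC(=O)C(=C)[C@H]12 | intermediate
32 | (6R,7R,8S)-14-acetoxy-8,15-dihydroxygermacra-1(10),4,11(13)-trien-6,12-olide | O[C@H]1C/C(COC(C)=O)=C\CC/C(CO)=C\[C@H]2OC(=O)C(=C)[C@H]12 | intermediate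
33 | (6R,7R,8S)-14-acetoxy-8-hydroxy-15-oxogermacra-1(10),4,11(13)-trien-6,12-olide | O[C@H]1C/C(COC(C)=O)=C\CC/C(C=O)=C\[C@H]2OC(=O)C(=C)[C@H]12 | intermediate
34 | ethyl 2-(hydroxymethyl)acrylate | C=C(CO)C(=O)OCC | starting material
35 | ethyl 2-{[(tert-butyldimethylsilyl)oxy]methyl}acrylate | C=C(CO[Si](C)(C)C(C)(C)C)C(=O)OCC | intermediate
36 | 2-{[(tert-butyldimethylsilyl)oxy]methyl}acrylic acid | C=C(CO[Si](C)(C)C(C)(C)C)C(=O)O | intermediate
37 | mixed anhydride of 36 and 2,4,6-trichlorobenzoic acid (not isolated) | C=C(CO[Si](C)(C)C(C)(C)C)C(=O)OC(=O)c1c(Cl)cc(Cl)cc1Cl | intermediate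
38 | O-TBS ether of the target (side-chain hydroxyl silylated) | C=C(CO[Si](C)(C)C(C)(C)C)C(=O)O[C@H]1C/C(COC(C)=O)=C\CC/C(C=O)=C\[C@H]2OC(=O)C(=C)[C@H]12 | intermediate
39 | CNP0198933.2, (6R,7R,8S)-14-acetoxy-8-[2-(hydroxymethyl)acryloyloxy]-15-oxogermacra-1(10),4,11(13)-trien-6,12-olide | C=C(CO)C(=O)O[C@H]1C/C(COC(C)=O)=C\CC/C(C=O)=C\[C@H]2OC(=O)C(=C)[C@H]12 | target

**Step count**
Total: 25 steps. Longest linear sequence: 19 steps (1–6, 9–13, 16–21, 24, 25).

**Steps most likely to fail**

Step 19. Ring closure may be outrun by intermolecular coupling, and attack may come from the wrong face of the C6 carbonyl. The fallback sets C6 by reduction of a ketone instead of by addition to an aldehyde. It sets out from 28 and comes back at 31.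
- The CrCl2/NiCl2 closure is run at 20 °C and worked up cold without the warming period. This should leave the ring-closed C6-epimeric hydroxy esters F1.
- Dess–Martin oxidation merges the epimers into the ten-membered C6 enone F2.
- Corey–Bakshi–Shibata reduction follows, with BH3·SMe2 and the oxazaborolidine enantiomer picked for hydride delivery to the face that gives 6R. It gives the 6R hydroxy ester F3.
- PPTS in warm toluene closes the lactone to 31.

Step 16. The free C8 hydroxyl may close on the C12 ester before step 17 can cap it, and aldehyde 19 may drift into conjugation under amine and Lewis acid. The fallback turns the first process into the protecting step. It sets out from 26 and comes back at 32.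
- Adduct 26 is driven with PPTS to the 8,12-olide thioimide F4, in which the lactone masks O8 and keeps C12 activated.
- i-Bu2AlH at −78 °C gives the 8,12-olide aldehyde F5.
- Closure under the conditions of step 19 gives the ring-closed 6-hydroxy-8,12-olide F6.
- O6 of that compound takes over the C12 acyl group (translactonisation, completed with PPTS if needed) to give the 8-hydroxy-6,12-olide TBDPS ether F7.
- HF·pyridine removes the TBDPS group and gives 32.

Step 18. Hydride may also reach the acetate or the C12 ester, and the aldehyde may epimerise or conjugate at C7 during work-up. The fallback changes both the leaving group and the hydride source. It sets out from 27 and comes back at 28.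
- MeONHMe·HCl and imidazole in CH2Cl2 displace the auxiliary to give the Weinreb amide F8.
- Hydrozirconation with Cp2Zr(H)Cl in THF at rt, a reduction that prefers amides to esters, gives 28 after a neutral work-up on silica.

**Further compounds**
F1 | step 19 | ring-closed C6-epimeric hydroxy esters (C7 and C8 as in 28) | CC(C)(C)[Si](C)(C)O[C@H]1C/C(COC(C)=O)=C\CC/C(CO[Si](c2ccccc2)(c2ccccc2)C(C)(C)C)=C\C(O)[C@@H]1C(=C)C(=O)OC
F2 | step 19 | ten-membered C6 enone | CC(C)(C)[Si](C)(C)O[C@H]1C/C(COC(C)=O)=C\CC/C(CO[Si](c2ccccc2)(c2ccccc2)C(C)(C)C)=C\C(=O)[C@@H]1C(=C)C(=O)OC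
F3 | step 19 | 6R hydroxy ester | CC(C)(C)[Si](C)(C)O[C@H]1C/C(COC(C)=O)=C\CC/C(CO[Si](c2ccccc2)(c2ccccc2)C(C)(C)C)=C\[C@@H](O)[C@@H]1C(=C)C(=O)OC
F4 | step 16 | 8,12-olide thioimide | O=C1O[C@@H](C/C(COC(C)=O)=C\CC/C(CO[Si](c2ccccc2)(c2ccccc2)C(C)(C)C)=C\I)[C@H](C(=O)N2C(=S)SC[C@H]2Cc2ccccc2)C1=C
F5 | step 16 | 8,12-olide aldehyde | O=C1O[C@@H](C/C(COC(C)=O)=C\CC/C(CO[Si](c2ccccc2)(c2ccccc2)C(C)(C)C)=C\I)[C@H](C=O)C1=C
F6 | step 16 | ring-closed 6-hydroxy-8,12-olide | O=C2O[C@H]1C/C(COC(C)=O)=C\CC/C(CO[Si](c3ccccc3)(c3ccccc3)C(C)(C)C)=C\[C@@H](O)[C@@H]1C2=C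
F7 | step 16 | 8-hydroxy-6,12-olide TBDPS ether | O[C@H]1C/C(COC(C)=O)=C\CC/C(CO[Si](c2ccccc2)(c2ccccc2)C(C)(C)C)=C\[C@H]2OC(=O)C(=C)[C@H]12
F8 | step 18 | Weinreb amide | CC(C)(C)[Si](C)(C)O[C@@H](C/C(COC(C)=O)=C\CC/C(CO[Si](c1ccccc1)(c1ccccc1)C(C)(C)C)=C\I)[C@H](C(=O)N(C)OC)C(=C)C(=O)OC
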